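Watch one ratio.

    starting material + free catalyst ⇌ catalyst intermediate A (K1 = 380 M⁻¹, k1 = 520 M⁻¹ min⁻¹)
    coupling partner + catalyst intermediate A → free catalyst + target (k2 = 3.2 M⁻¹ min⁻¹)
    second substrate + free catalyst ⇌ catalyst intermediate B (K3 = 0.76 M⁻¹, k3 = 22 M⁻¹ min⁻¹)
    coupling partner + catalyst intermediate B → free catalyst + second product (k4 = 9.6 M⁻¹ min⁻¹)
    starting material + protic impurity → quenched substrate (k5 = 0.16 M⁻¹ min⁻¹)
    free catalyst + added ligand ⇌ idle complex (K6 = 2500 M⁻¹, k6 = 570 M⁻¹ min⁻¹)

starting material 0.83 M; second substrate 1.66 M; coupling partner 1.66 M; protic impurity 0.415 M; free catalyst 17 mM; added ligand 23 mM

- apparent order in coupling partner when 20% of the starting material are converted (percent change of the rate of making target for one percent more coupling partner charged)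
- apparent order in free catalyst when 20% of the starting material are converted (percent change of the rate of making target for one percent more free catalyst charged)

In this flask the starting material takes up free catalyst at 432 min⁻¹ per free catalyst, far faster than catalyst intermediate A leaves by falling apart or by step 2, at 6.68 min⁻¹ together. So I take free catalyst as settled and fold the givens into one number, 64.6 at the full charge: the holding number, catalyst intermediate A per free catalyst. Step 2 makes up 79.5% of the exit. The number therefore follows the fraction of starting material left, divided by the exit with its step 2 part cut to the fraction of coupling partner left.

At 20% conversion, taking the coupling partner as unspent, it is 51.7. Intermediate A is then the resting state, and my order in coupling partner is 0.985.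

The number holds no catalyst charge, though, so by itself it gives an order of 1 in catalyst, and one number is not enough here. Free catalyst also leaks into the idle complex, which drains intermediate A on a time of 3.94 min. Reaching the mark takes about 1.02 min at starting rates, which is shorter, so I reckon about 25.9% of the catalyst lost by then. A larger charge arrives sooner and loses less, so I commit to a little above 1.

The forecast gives 0.97 and 1.12. Its order in coupling partner is lower than mine, and it holds that “a larger charge reaches that point sooner”.

The flask gives 0.97 and 1.1. In this flask at 1.18 min, intermediate A has a half-life by step 2 of 0.14 min, far shorter than the 5.7 min half-life of starting material by forward step 1 alone, and its making runs at 0.972 of its using up. The holding number taken to the fractions left at 1.50 min gives 52.9, and the flask then holds 74.6% of the catalyst as intermediate A against 1.38% free, a ratio of 54.1.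

(The numbers of this flask are invented; no experiment stands behind them.)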